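**Ochre's books.** The ochre run shows where the substrate, our limiting reagent, goes. After 4.00 h it reads 64 % substrate and 31 % product, counted free plus bound, and the 0.600 mM missing stands against 0.70 mM of catalyst charged. In the violet run, 0.720 mM is missing after 4.00 h against 0.23 mM of catalyst. With a scatter of 2 percentage points on each reading this is a hint, no more, that some substrate sits bound outside the catalyst.

| setting | ochre | violet | dusk | autumn | winter | dawn | spring |
|---|---|---|---|---|---|---|---|
| substrate | 0.012 M | 0.012 M | 0.012 M | 0.025 M | 0.050 M | 0.10 M | 0.20 M |
| free catalyst | 0.70 mM | 0.23 mM | 0.47 mM | 0.47 mM | 0.47 mM | 0.47 mM | 0.47 mM |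
| remark | run made earlier | run made earlier |  |  |  |  |  |
| time |  |  | 12 h | 12 h | 12 h | 12 h | 12 h |

| run | time / h | product / % | substrate / % |
|---|---|---|---|
| ochre | 0.333 | 0 | 98 |
| ochre | 0.500 | 0 | 94 |
| ochre | 1.00 | 5 | 89 |
| ochre | 1.50 | 13 | 87 |
| ochre | 2.50 | 21 | 74 |
| ochre | 4.00 | 31 | 64 |
| violet | 0.667 | 8 | 95 |
| violet | 1.33 | 1 | 96 |
| violet | 2.00 | 7 | 91 |
| violet | 3.00 | 9 | 88 |
| violet | 4.00 | 7 | 87 |

(each reading ± 2 percentage points)

- a reading or a percentage of product counts all its forms, free or not
- the concentration of product that is asked is that of its free form alone
- "hardly changes" means that all values lie within two and a half points (for a concentration: within two and a half percent of the largest)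
- a reading of substrate is of its free form alone

**Cycle time.** We carry one quantity: the cycle time, meaning catalyst charged divided by the rate of total product, or the hours one catalyst takes per product made 0.673 h. That is the ochre reading, between 1.00 h and 4.00 h. Violet, with a third of the catalyst, reads 0.750 h over its last three readings.

**Our reckoning.** Dusk has ochre's substrate charge, so ochre's cycle gives 8.38 mM of total product in 12 h. We commit to less: ochre's substrate already reads 64 % after 4.00 h, and any wait for substrate lengthens the cycle. A cycle is a wait for substrate plus a held time, and both earlier runs start from the same charge, 0.012 M, so we leave the two parts unsplit. If the cycle were held time throughout, spring stays near 8.38 mM; if it were wait throughout, spring reaches 140 mM. So we expect total product to rise with the charge, and free product to lag behind it as bound substrate and product grow.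

1. [product] (only what is free in solution) at the end for dusk, autumn, winter, dawn, spring, in this order
2. the shape of the row from first to last (falls all the way / falls, then rises / rises all the way / hardly changes / rises, then falls)

**The result.** The forecast stood at 0.0075 M for dusk and 0.0075 M for spring, hardly changes, in its words “Free product ≈ total product, and the row is flat”. The flasks give 0.00582 M, 0.00863 M, 0.00963 M, 0.00781 M and 0.00487 M: the row rises, then falls, turning at 0.045 M.

    substrate + free catalyst → catalyst intermediate A (k = 201 M⁻¹ h⁻¹)
    catalyst intermediate A → catalyst intermediate B (k = 126 h⁻¹)
    catalyst intermediate B → free catalyst + product (k = 4.56 h⁻¹)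
    substrate + product ⇌ idle adduct, settled at all times (K = 22.0 M⁻¹)

**Books closed.** Reckoned from total product, the average cycle time is 0.875 h in dusk and 0.256 h in spring. At 12 h in spring, the wait for substrate, 0.0310 h, is shorter than the 0.219 h mean lifetime of catalyst intermediate B, the resting state, which holds 84.9 % of the spring catalyst. Spring's total product is 22.1 mM, of which idle adduct holds 17.2 mM, and 0.00487 M stands free.

The runs were computed with made-up constants, noise included.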